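## Retrosynthetic overview
- The last step is global O‑demethylation of the heptamethyl ether. The (E)‑stilbene is made at the start by a Heck coupling on 5‑bromosalicylaldehyde.
- Each trans‑2,3‑diaryl‑dihydrobenzofuran (DHB) comes from a chiral sulfonium‑ylide [4+1] annulation. An o‑quinone methide (o‑QM) from an o‑hydroxybenzhydryl sulfone gives C3 and the benzo ring, and a 4‑methoxybenzylide gives C2. This forms the C2–C3 and C2–O bonds and sets trans and the absolute configuration.
- Ring order: DHB2 (the resorcinol‑type ring) is formed first. Its C4–Br is turned into an aryllithium and added to the styryl‑salicylaldehyde. The resulting benzhydrol is converted to a sulfone, and a second [4+1] forms DHB1.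
- The DHB2 sulfone is built from 1‑bromo‑3,5‑dimethoxybenzene by Vilsmeier formylation, selective ortho‑demethylation, aryl‑Grignard addition and sulfinate substitution.
- The chiral sulfonium salt comes from trans‑2,5‑dimethylthiolane, which is made from enantiopure hexane‑2,5‑diol, and 4‑methoxybenzyl bromide.

Assumptions:
- "trans" means an (E)‑stilbene and both DHBs 2,3‑trans. All four stereocentres are S in the target SMILES.
- The trans‑dimethylthiolane enantiomer used is the one that gives the (2S,3S) sense in each annulation. Either enantiomer of the sulfide can be made from the corresponding hexanediol.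

## Route

**Step 1**
Reactants: 1 (5‑bromo‑2‑hydroxybenzaldehyde); 2 (3,5‑dimethoxystyrene)
Product: 3 ((E)‑5‑(3,5‑dimethoxystyryl)‑2‑hydroxybenzaldehyde)
Conditions: Pd(OAc)2, P(o‑tol)3, Et3N, DMF, 100 °C
Reagents that add atoms: none
Why: Mizoroki–Heck coupling of the aryl bromide with the styrene gives the (E)‑stilbene by syn‑carbopalladation and β‑H elimination. The free phenol and aldehyde are tolerated, and no stereocentre is formed.

**Step 2**
Reactants: 4 (1‑bromo‑3,5‑dimethoxybenzene)
Product: 5 (2‑bromo‑4,6‑dimethoxybenzaldehyde)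
Conditions: POCl3, DMF, 0 → 70 °C; then aq. NaOAc
Reagents that add atoms: N,N‑dimethylformamide, CN(C)C=O; water, O
Why: Vilsmeier–Haack formylation goes to the position ortho to one OMe and para to the other. This is the most activated and less hindered site, between Br and OMe.

**Step 3**
Reactants: 5
Product: 6 (2‑bromo‑6‑hydroxy‑4‑methoxybenzaldehyde)
Conditions: BCl3, CH2Cl2, −78 → 0 °C
Reagents that add atoms: none
Why: BCl3 chelates the aldehyde O and the adjacent OMe, so only the ortho OMe is cleaved (chelation‑controlled ether cleavage). The para OMe is untouched, and the other ortho position carries Br.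

**Step 4**
Reactants: 4 (1‑bromo‑3,5‑dimethoxybenzene)
Product: 7 (3,5‑dimethoxyphenylmagnesium bromide)
Conditions: Mg turnings, I2 (cat.), THF, 40 °C → reflux
Reagents that add atoms: magnesium, [Mg]
Why: Oxidative insertion of Mg into the aryl C–Br bond (Grignard formation). No stereocentre is involved, and the solution is used directly in Step 5.

**Step 5**
Reactants: 6 (2‑bromo‑6‑hydroxy‑4‑methoxybenzaldehyde); 7 (3,5‑dimethoxyphenylmagnesium bromide)
Product: 8 ((2‑bromo‑6‑hydroxy‑4‑methoxyphenyl)(3,5‑dimethoxyphenyl)methanol, racemic at the carbinol)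
Conditions: 7 (2.5 equiv), THF, 0 °C → rt; then aq. NH4Cl
Reagents that add atoms: none
Why: The first equivalent of Grignard deprotonates the phenol, and the next adds 1,2 to the aldehyde (Grignard addition). The carbinol stereocentre is irrelevant because it is destroyed in Steps 6 and 10.

**Step 6**
Reactants: 8
Product: 9 (3‑bromo‑2‑[(3,5‑dimethoxyphenyl)(tosyl)methyl]‑5‑methoxyphenol, o‑QM precursor)
Conditions: TolSO2Na, HCO2H, MeCN/H2O, rt
Reagents that add atoms: sodium p‑toluenesulfinate, Cc1ccc(S(=O)(=O)[O-])cc1.[Na+]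
Why: The electron‑rich o‑hydroxybenzhydrol ionizes through the o‑QM or benzhydryl cation, and S‑attack by sulfinate gives the bench‑stable sulfone (substitution via o‑QM). The carbinol configuration is lost.

**Step 7**
Reactants: 10 (enantiopure hexane‑2,5‑diol)
Product: 11 (enantiopure hexane‑2,5‑diyl dimethanesulfonate)
Conditions: MsCl, Et3N, CH2Cl2, 0 °C
Reagents that add atoms: methanesulfonyl chloride, CS(=O)(=O)Cl
Why: Sulfonylation of the two secondary alcohols occurs with retention, because the C–O bonds are not broken.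

**Step 8**
Reactants: 11
Product: 12 (trans‑2,5‑dimethylthiolane)
Conditions: Na2S·9H2O, DMF, 60 °C; isolated by distillation
Reagents that add atoms: sodium sulfide, [Na+].[Na+].[S-2]
Why: Sequential intermolecular and intramolecular SN2 displacements by sulfide invert both carbons. This gives the C2‑symmetric trans‑thiolane with descriptors opposite to those of the diol, because S replaces O with the same CIP priority order.

**Step 9**
Reactants: 12 (trans‑2,5‑dimethylthiolane); 13 (4‑methoxybenzyl bromide)
Product: 14 (trans‑1‑(4‑methoxybenzyl)‑2,5‑dimethylthiolanium tetrafluoroborate)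
Conditions: AgBF4, MeCN, 0 °C → rt, dark
Reagents that add atoms: silver tetrafluoroborate, [Ag+].F[B-](F)(F)F (BF4⁻ stays as counter‑ion; Ag leaves as AgBr)
Why: S‑alkylation of the sulfide (sulfonium formation), with Ag+ removing bromide. The C2‑symmetric sulfide has homotopic S lone pairs, so only one sulfonium diastereomer forms.

**Step 10**
Reactants: 9 (o‑QM precursor sulfone); 14 (chiral sulfonium salt of the enantiomeric series that gives (2S,3S)‑15)
Product: 15 ((2S,3S)‑4‑bromo‑3‑(3,5‑dimethoxyphenyl)‑6‑methoxy‑2‑(4‑methoxyphenyl)‑2,3‑dihydrobenzofuran)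
Conditions: Cs2CO3, MeCN, rt → 40 °C
Reagents that add atoms: none
Why: Sulfur‑ylide [4+1] annulation (Corey–Chaykovsky type). Base converts 9 into the o‑QM by loss of sulfinate and 14 into the chiral benzylide. The ylide adds to the o‑QM carbon, and the chiral sulfide sets the face and hence C3. The phenoxide then displaces the sulfide 5‑exo‑tet, which sets C2. Reversible betaine formation and anti ring closure give trans‑(2S,3S). The sulfide 12 is released and can be recovered.

**Step 11**
Reactants: 15; 3
Product: 16 (benzhydrol joining the DHB2 C4 to the 2‑hydroxy‑5‑styrylphenyl ring; (2S,3S) centres retained, carbinol epimeric)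
Conditions: n‑BuLi (1.05 equiv), THF, −78 °C, 30 min; then the sodium phenoxide of 3 (1.3 equiv, from NaH, 1.4 equiv), −78 → 0 °C
Reagents that add atoms: none
Why: Br/Li exchange, then 1,2‑addition of the aryllithium to the aldehyde. At −78 °C the DHB stereocentres are not deprotonated, and the new carbinol stereocentre is discarded in Step 12.

**Step 12**
Reactants: 16
Product: 17 (o‑QM precursor sulfone)
Conditions: TolSO2Na, HCO2H, MeCN/H2O, rt
Reagents that add atoms: sodium p‑toluenesulfinate, Cc1ccc(S(=O)(=O)[O-])cc1.[Na+]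
Why: Same substitution via o‑QM as Step 6. Both carbinol epimers converge on one sulfone, so the carbinol configuration is irrelevant.

**Step 13**
Reactants: 17; 14 (of the sense that gives the drawn configuration of 18)
Product: 18 (heptamethyl trimer, (2S,3S)/(2S,3S), E‑styryl)
Conditions: Cs2CO3, MeCN, rt → 40 °C
Reagents that add atoms: none
Why: The second sulfur‑ylide [4+1] annulation forms DHB1 by the same mechanism as Step 10. The chiral ylide controls C2 and C3 as (2S,3S) trans, and matched induction with the DHB2 centres is assumed.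

**Step 14**
Reactants: 18
Product: 19 (trans‑diptoindonesin B)
Conditions: BBr3 (15 equiv), CH2Cl2, −78 °C → 0 °C, then rt only if needed; quench with MeOH, then aq. NaHCO3
Reagents that add atoms: none
Why: BBr3 cleaves all seven aryl methyl ethers (Lewis‑acid demethylation). The stilbene, the benzylic C–O bonds and the stereocentres survive at low temperature.

## Compound list
1 | 5‑bromo‑2‑hydroxybenzaldehyde | O=Cc1cc(Br)ccc1O | starting material
2 | 3,5‑dimethoxystyrene | C=Cc1cc(OC)cc(OC)c1 | starting material
3 | (E)‑5‑(3,5‑dimethoxystyryl)‑2‑hydroxybenzaldehyde | O=Cc1cc(/C=C/c2cc(OC)cc(OC)c2)ccc1O | intermediate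
4 | 1‑bromo‑3,5‑dimethoxybenzene | COc1cc(Br)cc(OC)c1 | starting material
5 | 2‑bromo‑4,6‑dimethoxybenzaldehyde | COc1cc(OC)c(C=O)c(Br)c1 | intermediate
6 | 2‑bromo‑6‑hydroxy‑4‑methoxybenzaldehyde | COc1cc(O)c(C=O)c(Br)c1 | intermediate
7 | 3,5‑dimethoxyphenylmagnesium bromide | COc1cc(OC)cc([Mg]Br)c1 | intermediate
8 | (2‑bromo‑6‑hydroxy‑4‑methoxyphenyl)(3,5‑dimethoxyphenyl)methanol | COc1cc(OC)cc(C(O)c2c(O)cc(OC)cc2Br)c1 | intermediate
9 | 3‑bromo‑2‑[(3,5‑dimethoxyphenyl)(tosyl)methyl]‑5‑methoxyphenol | COc1cc(OC)cc(C(c2c(O)cc(OC)cc2Br)S(=O)(=O)c2ccc(C)cc2)c1 | intermediate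
10 | hexane‑2,5‑diol (one enantiomer of the C2‑symmetric isomer; the SMILES omit the configurations of 10, 11, 12 and 14) | CC(O)CCC(C)O | starting material
11 | hexane‑2,5‑diyl dimethanesulfonate (one enantiomer) | CC(OS(C)(=O)=O)CCC(C)OS(C)(=O)=O | intermediate
12 | trans‑2,5‑dimethylthiolane | CC1CCC(C)S1 | intermediate (chiral sulfide, recovered in Steps 10 and 13)
13 | 4‑methoxybenzyl bromide | COc1ccc(CBr)cc1 | starting material
14 | trans‑1‑(4‑methoxybenzyl)‑2,5‑dimethylthiolanium tetrafluoroborate | COc1ccc(C[S+]2C(C)CCC2C)cc1.F[B-](F)(F)F | intermediate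
15 | (2S,3S)‑4‑bromo‑3‑(3,5‑dimethoxyphenyl)‑6‑methoxy‑2‑(4‑methoxyphenyl)‑2,3‑dihydrobenzofuran | Brc1cc(OC)cc2c1[C@H](c1cc(OC)cc(OC)c1)[C@@H](c1ccc(OC)cc1)O2 | intermediate
16 | benzhydrol from 15 and 3 (carbinol epimeric) | COc1cc(OC)cc(/C=C/c2ccc(O)c(C(O)c3cc(OC)cc4c3[C@H](c3cc(OC)cc(OC)c3)[C@@H](c3ccc(OC)cc3)O4)c2)c1 | intermediate
17 | tosyl sulfone of 16 | COc1cc(OC)cc(/C=C/c2ccc(O)c(C(S(=O)(=O)c5ccc(C)cc5)c3cc(OC)cc4c3[C@H](c3cc(OC)cc(OC)c3)[C@@H](c3ccc(OC)cc3)O4)c2)c1 | intermediate
18 | heptamethyl trimer: (2S,3S)‑3‑[(2S,3S)‑3‑(3,5‑dimethoxyphenyl)‑6‑methoxy‑2‑(4‑methoxyphenyl)‑2,3‑dihydrobenzofuran‑4‑yl]‑5‑[(E)‑3,5‑dimethoxystyryl]‑2‑(4‑methoxyphenyl)‑2,3‑dihydrobenzofuran | COc1ccc([C@H]2Oc3ccc(/C=C/c4cc(OC)cc(OC)c4)cc3[C@@H]2c2cc(OC)cc3c2[C@H](c2cc(OC)cc(OC)c2)[C@@H](c2ccc(OC)cc2)O3)cc1 | intermediate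
19 | trans‑diptoindonesin B | Oc1ccc([C@H]2Oc3ccc(/C=C/c4cc(O)cc(O)c4)cc3[C@@H]2c2cc(O)cc3c2[C@H](c2cc(O)cc(O)c2)[C@@H](c2ccc(O)cc2)O3)cc1 | target

## Totals
Total steps: 14, including four reagent preparations (Steps 4, 7, 8, 9). Longest linear sequence: 9 (Steps 2, 3, 5, 6, 10, 11, 12, 13, 14).

Three steps most likely to fail:
1. **Step 13 (second [4+1]).** The o‑QM is very hindered, and the chiral ylide may give low ee or dr, or be mismatched with the DHB2 centres. Fallback: run both [4+1] steps with an achiral sulfonium ylide (tetrahydrothiophene‑derived) to give racemic, diastereomeric trans permethyl trimers, then isolate the (S,S,S,S) isomer 18 by chiral preparative SFC or HPLC.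
2. **Step 11 (hindered aryl‑Li addition to a phenoxide aldehyde).** The aryllithium may undergo competing benzylic deprotonation or protonation, and the deactivated aldehyde may react poorly. Fallback: convert 15 to its 4‑Bpin by Miyaura borylation, then add it to 3 by Rh(I)‑catalysed 1,2‑addition, avoiding strongly basic organometallics.
3. **Step 14 (global BBr3 demethylation).** It may cause stilbene isomerization, hydrobromination, or Lewis‑acid opening of the benzylic DHB C2–O bonds. Fallback: rebuild the route with the phenols as MOM ethers (MOM analogues of 2, 13 and the resorcinol‑derived fragments) and remove them at the end with PPTS or HCl in MeOH at rt, avoiding strong Lewis acids.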